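Assumption: locants C1–C15 follow germacrane numbering (C6 carbinol, C7/C8 lactone fusion, C12 lactone carbonyl, C13 exocyclic methylene, C14 acyloxymethyl, C15 methyl); in these terms the target is (1(10)Z,4S,5R,6S,7S,8S).

**Retrosynthetic overview**
1. Oxirane last: the 4,5-epoxide comes from hydroxyl-directed peracid epoxidation of the macrocyclic (4Z)-6-ol, threo by allylic 1,3-strain.
2. Ten-membered carbocycle second: the C6–C7 bond and the 11(13)-methylene come from a new intramolecular chromium allylation of a Z-enal by a 3-(bromomethyl)butenolide; this sets C6 and C7.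
3. Butenolide ring first: ring-closing metathesis of the 2-(bromomethyl)acrylate of a C8 vinyl carbinol; C8 comes from (S)-epichlorohydrin (C9–C10 by alkenyllithium epoxide opening, C7 by sulfonium ylide homologation).
4. The C1=C10 geometry comes from Mo-catalysed syn-hydrostannation/iodination of a propargylic alcohol; C1–C6 and C15 (with the 4Z alkene) come from neryl acetate; the tiglate goes on C14 before any ring is made.
5. Ring order: butenolide, then cyclodecadiene, then oxirane.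

**Route**

Step 1
Reactants: 1 neryl acetate
Product: 2 6,7-epoxyneryl acetate
Conditions: mCPBA (1.0 equiv), NaHCO3, CH2Cl2, 0 °C
Reagents that add atoms: mCPBA (3-chloroperbenzoic acid), OOC(=O)c1cccc(Cl)c1
Why: Prilezhaev epoxidation is faster at the remote electron-rich trisubstituted alkene than at the alkene deactivated by the allylic acetate; the new oxirane CH is racemic and is destroyed in step 2.

Step 2
Reactants: 2 6,7-epoxyneryl acetate
Product: 4 (2Z)-3-methyl-6-oxohex-2-en-1-yl acetate, via diol 3 (not isolated)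
Conditions: H5IO6 (1.2 equiv), THF/H2O, 0 °C to rt
Reagents that add atoms: none
Why: Acidic epoxide hydrolysis followed by Malaprade glycol cleavage gives the C1 aldehyde and leaves the Z-allylic acetate untouched.

Step 3
Reactants: 4 (2Z)-3-methyl-6-oxohex-2-en-1-yl acetate
Product: 6 (2Z)-3-methylhept-2-en-6-yn-1-ol, via alkynyl acetate 5 (not isolated)
Conditions: dimethyl (1-diazo-2-oxopropyl)phosphonate (1.3 equiv), K2CO3 (3 equiv), MeOH, 0 °C to rt, 14 h
Reagents that add atoms: dimethyl (1-diazo-2-oxopropyl)phosphonate, CC(=O)C(=[N+]=[N-])P(=O)(OC)OC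
Why: Ohira–Bestmann (Seyferth–Gilbert) homologation turns the aldehyde into the terminal alkyne (new carbon = C10), and the same K2CO3/MeOH medium transesterifies the acetate.

Step 4
Reactants: 6 (2Z)-3-methylhept-2-en-6-yn-1-ol
Product: 7 tert-butyl(dimethyl){[(2Z)-3-methylhept-2-en-6-yn-1-yl]oxy}silane
Conditions: TBSCl, imidazole, CH2Cl2, rt
Reagents that add atoms: tert-butyldimethylsilyl chloride, CC(C)(C)[Si](C)(C)Cl
Why: Standard silylation of the primary allylic alcohol protects O6 through the organolithium steps.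

Step 5
Reactants: 7 tert-butyl(dimethyl){[(2Z)-3-methylhept-2-en-6-yn-1-yl]oxy}silane
Product: 9 (6Z)-8-[(tert-butyldimethylsilyl)oxy]-6-methyloct-6-en-2-yn-1-ol, via lithium acetylide 8 (not isolated)
Conditions: n-BuLi (1.1 equiv), THF, −78 °C; (CH2O)n, −78 °C to rt
Reagents that add atoms: formaldehyde (from paraformaldehyde), C=O
Why: Acetylide addition to formaldehyde installs C14 as a propargylic alcohol.

Step 6
Reactants: 9 (6Z)-8-[(tert-butyldimethylsilyl)oxy]-6-methyloct-6-en-2-yn-1-ol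
Product: 10 (2E,6Z)-8-[(tert-butyldimethylsilyl)oxy]-6-methyl-2-(tributylstannyl)octa-2,6-dien-1-ol
Conditions: Bu3SnH (2 equiv), Mo(CO)3(CNtBu)3 (3 mol%), hydroquinone (10 mol%), THF, 60 °C
Reagents that add atoms: tributyltin hydride, CCCC[SnH](CCCC)CCCC
Why: Molybdenum-catalysed hydrostannation of propargylic alcohols puts tin on the carbon next to the carbinol by syn addition, so C2 ends up cis to CH2OH (the C1=C10 geometry of the target).

Step 7
Reactants: 10 (2E,6Z)-8-[(tert-butyldimethylsilyl)oxy]-6-methyl-2-(tributylstannyl)octa-2,6-dien-1-ol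
Product: 11 (2E,6Z)-8-[(tert-butyldimethylsilyl)oxy]-2-iodo-6-methylocta-2,6-dien-1-ol
Conditions: I2 (1.05 equiv), CH2Cl2, 0 °C
Reagents that add atoms: iodine, II
Why: Iododestannylation proceeds with retention of alkene geometry.

Step 8
Reactants: 11 (2E,6Z)-8-[(tert-butyldimethylsilyl)oxy]-2-iodo-6-methylocta-2,6-dien-1-ol
Product: 12 4-methoxybenzyl ether of 11
Conditions: NaH, PMBCl, n-Bu4NI (cat.), THF/DMF, 0 °C to rt
Reagents that add atoms: 4-methoxybenzyl chloride, COc1ccc(CCl)cc1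
Why: Williamson etherification masks O14 with a group orthogonal to the TBS ether on O6.

Step 9
Reactants: 12 4-methoxybenzyl ether of 11, 13 (S)-epichlorohydrin
Product: 15 (2S,4Z,8Z)-10-[(tert-butyldimethylsilyl)oxy]-1-chloro-4-{[(4-methoxybenzyl)oxy]methyl}-8-methyldeca-4,8-dien-2-ol, via alkenyllithium 14 (not isolated)
Conditions: t-BuLi (2.1 equiv), Et2O, −78 °C, 20 min; 13 (1.5 equiv), BF3·OEt2 (1.5 equiv), −78 °C
Reagents that add atoms: none
Why: Iodine–lithium exchange retains the alkene geometry and the BF3-promoted SN2 opening of the epoxide at its CH2 terminus forms C9–C10; the C8 stereocentre is carried unchanged from (S)-epichlorohydrin.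

Step 10
Reactants: 15 (2S,4Z,8Z)-10-[(tert-butyldimethylsilyl)oxy]-1-chloro-4-{[(4-methoxybenzyl)oxy]methyl}-8-methyldeca-4,8-dien-2-ol
Product: 17 (3S,5Z,9Z)-11-[(tert-butyldimethylsilyl)oxy]-5-{[(4-methoxybenzyl)oxy]methyl}-9-methylundeca-1,5,9-trien-3-ol, via terminal epoxide 16 (not isolated)
Conditions: Me3S+ I− (4 equiv), n-BuLi (3.9 equiv), THF, −20 °C to rt
Reagents that add atoms: trimethylsulfonium iodide, C[S+](C)C.[I-]
Why: The alkoxide closes to the terminal epoxide (Williamson), and dimethylsulfonium methylide opens it at CH2 and eliminates Me2S to the one-carbon-homologated allylic alcohol; no bond to C8 is broken.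

Step 11
Reactants: 17 (3S,5Z,9Z)-11-[(tert-butyldimethylsilyl)oxy]-5-{[(4-methoxybenzyl)oxy]methyl}-9-methylundeca-1,5,9-trien-3-ol
Product: 18 (3S,5Z,9Z)-11-[(tert-butyldimethylsilyl)oxy]-5-(hydroxymethyl)-9-methylundeca-1,5,9-trien-3-ol
Conditions: DDQ (1.3 equiv), CH2Cl2/pH 7 buffer, 0 °C
Reagents that add atoms: none
Why: Oxidative cleavage of the 4-methoxybenzyl ether with DDQ under buffered conditions leaves the silyl ether and the alkenes alone.

Step 12
Reactants: 18 (3S,5Z,9Z)-11-[(tert-butyldimethylsilyl)oxy]-5-(hydroxymethyl)-9-methylundeca-1,5,9-trien-3-ol, 19 tigloyl chloride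
Product: 20 (2Z,6Z)-8-[(tert-butyldimethylsilyl)oxy]-2-[(2S)-2-hydroxybut-3-en-1-yl]-6-methylocta-2,6-dien-1-yl (2E)-2-methylbut-2-enoate
Conditions: 19 (1.1 equiv), 2,4,6-collidine, CH2Cl2, −78 to −20 °C
Reagents that add atoms: none
Why: Low-temperature acylation with a hindered α-branched acyl chloride and collidine is selective for the primary allylic O14 over the secondary O8.

Step 13
Reactants: 20 (2Z,6Z)-8-[(tert-butyldimethylsilyl)oxy]-2-[(2S)-2-hydroxybut-3-en-1-yl]-6-methylocta-2,6-dien-1-yl (2E)-2-methylbut-2-enoate, 21 2-(bromomethyl)acrylic acid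
Product: 22 (3S,5Z,9Z)-11-[(tert-butyldimethylsilyl)oxy]-9-methyl-5-({[(2E)-2-methylbut-2-enoyl]oxy}methyl)undeca-1,5,9-trien-3-yl 2-(bromomethyl)prop-2-enoate
Conditions: 21 (1.5 equiv), DCC (1.5 equiv), DMAP (5 mol%), CH2Cl2, 0 °C
Reagents that add atoms: none
Why: Steglich esterification acylates O8 with the unit that supplies C11, C12 and C13; DMAP is kept low and cold to spare the allylic bromide.

Step 14
Reactants: 22 (3S,5Z,9Z)-11-[(tert-butyldimethylsilyl)oxy]-9-methyl-5-({[(2E)-2-methylbut-2-enoyl]oxy}methyl)undeca-1,5,9-trien-3-yl 2-(bromomethyl)prop-2-enoate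
Product: 23 (2Z,6Z)-2-{[(2S)-4-(bromomethyl)-5-oxo-2,5-dihydrofuran-2-yl]methyl}-8-[(tert-butyldimethylsilyl)oxy]-6-methylocta-2,6-dien-1-yl (2E)-2-methylbut-2-enoate
Conditions: second-generation Grubbs catalyst RuCl2(=CHPh)(H2IMes)(PCy3) (10 mol%), toluene (5 mM), 80 °C
Reagents that add atoms: none
Why: Ring-closing metathesis between the vinyl group and the 1,1-disubstituted acrylate closes the butenolide (C7=C11) with loss of ethene; the trisubstituted alkenes and the tiglate are too hindered or electron-poor to compete.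

Step 15
Reactants: 23 (2Z,6Z)-2-{[(2S)-4-(bromomethyl)-5-oxo-2,5-dihydrofuran-2-yl]methyl}-8-[(tert-butyldimethylsilyl)oxy]-6-methylocta-2,6-dien-1-yl (2E)-2-methylbut-2-enoate
Product: 24 (2Z,6Z)-2-{[(2S)-4-(bromomethyl)-5-oxo-2,5-dihydrofuran-2-yl]methyl}-8-hydroxy-6-methylocta-2,6-dien-1-yl (2E)-2-methylbut-2-enoate
Conditions: 48% aq. HF, MeCN, 0 °C
Reagents that add atoms: none
Why: Acidic fluoride desilylation of the primary allylic TBS ether avoids amine bases that would alkylate at the allylic bromide.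

Step 16
Reactants: 24 (2Z,6Z)-2-{[(2S)-4-(bromomethyl)-5-oxo-2,5-dihydrofuran-2-yl]methyl}-8-hydroxy-6-methylocta-2,6-dien-1-yl (2E)-2-methylbut-2-enoate
Product: 25 (2Z,6Z)-2-{[(2S)-4-(bromomethyl)-5-oxo-2,5-dihydrofuran-2-yl]methyl}-6-methyl-8-oxoocta-2,6-dien-1-yl (2E)-2-methylbut-2-enoate
Conditions: activated MnO2 (20 equiv), CH2Cl2, rt
Reagents that add atoms: none
Why: Neutral MnO2 oxidation of the allylic alcohol gives the Z-enal without Z/E isomerisation and does not touch the allylic bromide.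

Step 17
Reactants: 25 (2Z,6Z)-2-{[(2S)-4-(bromomethyl)-5-oxo-2,5-dihydrofuran-2-yl]methyl}-6-methyl-8-oxoocta-2,6-dien-1-yl (2E)-2-methylbut-2-enoate
Product: 27 (1(10)Z,4Z,6R,7S,8S)-6-hydroxy-14-[(2E)-2-methylbut-2-enoyloxy]germacra-1(10),4,11(13)-trien-12,8-olide, via allylchromium dichloride 26 (not isolated)
Conditions: CrCl2 (6 equiv), THF/DMF (9:1), 25 °C, syringe-pump addition of 25 over 12 h (final 2 mM)
Reagents that add atoms: none
Why: Proposed new method: an intramolecular vinylogous Nozaki–Hiyama allylation with a 3-(bromomethyl)butenolide as allyl donor — CrCl2 reduces the allylic C–Br bond by two one-electron transfers to a σ-allyl species of trivalent chromium at C13, the enal oxygen binds chromium, and the butenolide β-carbon C7 attacks C6 through a six-membered chair transition state with allylic transposition, so the endocyclic C7=C11 bond becomes the exocyclic C11=C13 methylene and the ten-membered ring closes with O8 already in the lactone and O6 free; the allyl unit is locked E-like by the lactone ring (C8 trans to CH2Cr) and C5 sits equatorial, which gives the 6,7-anti pair (6R,7S), and C6 bonds to the face of C7 anti to the C8–C9 bond, which gives the less strained trans ring fusion (7S from 8S); the closest known reaction types are the CrCl2-mediated macrocyclisation of acyclic 2-(alkoxycarbonyl)allyl bromides onto aldehydes for ten-membered germacranolide rings and the intermolecular zinc or indium Barbier allylation of aldehydes with 3-(bromomethyl)furan-2(5H)-ones.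

Step 18
Reactants: 27 (1(10)Z,4Z,6R,7S,8S)-6-hydroxy-14-[(2E)-2-methylbut-2-enoyloxy]germacra-1(10),4,11(13)-trien-12,8-olide
Product: 28 (1(10)Z,4S,5R,6S,7S,8S)-4,5-epoxy-6-hydroxy-14-[(2E)-2-methylbut-2-enoyloxy]germacra-1(10),11(13)-dien-12,8-olide (CNP0116446.1)
Conditions: mCPBA (1.1 equiv), Na2HPO4, CH2Cl2, −20 to 0 °C
Reagents that add atoms: mCPBA (3-chloroperbenzoic acid), OOC(=O)c1cccc(Cl)c1
Why: Hydroxyl-directed Prilezhaev epoxidation of the Z-allylic alcohol goes through the conformer that avoids allylic 1,3-strain (H6 in the alkene plane, OH on the outer face) and gives the threo epoxy alcohol (4S,5R); the 1(10)-alkene is deactivated by its allylic ester and the two conjugated alkenes are electron-poor.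

**Compound list**
1 | neryl acetate, (2Z)-3,7-dimethylocta-2,6-dien-1-yl acetate | CC(C)=CCC/C(C)=C\COC(C)=O | starting material
2 | 6,7-epoxyneryl acetate, (2Z)-5-(3,3-dimethyloxiran-2-yl)-3-methylpent-2-en-1-yl acetate (racemic at the oxirane CH) | CC1(C)OC1CC/C(C)=C\COC(C)=O | intermediate
3 | (2Z)-6,7-dihydroxy-3,7-dimethyloct-2-en-1-yl acetate (racemic diol, not isolated) | CC(C)(O)C(O)CC/C(C)=C\COC(C)=O | intermediate
4 | (2Z)-3-methyl-6-oxohex-2-en-1-yl acetate | O=CCC/C(C)=C\COC(C)=O | intermediate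
5 | (2Z)-3-methylhept-2-en-6-yn-1-yl acetate (not isolated) | C#CCC/C(C)=C\COC(C)=O | intermediate
6 | (2Z)-3-methylhept-2-en-6-yn-1-ol | C#CCC/C(C)=C\CO | intermediate
7 | tert-butyl(dimethyl){[(2Z)-3-methylhept-2-en-6-yn-1-yl]oxy}silane | C#CCC/C(C)=C\CO[Si](C)(C)C(C)(C)C | intermediate
8 | lithium acetylide of 7 (not isolated) | [Li]C#CCC/C(C)=C\CO[Si](C)(C)C(C)(C)C | intermediate
9 | (6Z)-8-[(tert-butyldimethylsilyl)oxy]-6-methyloct-6-en-2-yn-1-ol | OCC#CCC/C(C)=C\CO[Si](C)(C)C(C)(C)C | intermediate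
10 | (2E,6Z)-8-[(tert-butyldimethylsilyl)oxy]-6-methyl-2-(tributylstannyl)octa-2,6-dien-1-ol | CCCC[Sn](CCCC)(CCCC)/C(CO)=C/CC/C(C)=C\CO[Si](C)(C)C(C)(C)C | intermediate
11 | (2E,6Z)-8-[(tert-butyldimethylsilyl)oxy]-2-iodo-6-methylocta-2,6-dien-1-ol | OC/C(I)=C\CC/C(C)=C\CO[Si](C)(C)C(C)(C)C | intermediate
12 | 4-methoxybenzyl ether of 11, 1-({[(2E,6Z)-8-[(tert-butyldimethylsilyl)oxy]-2-iodo-6-methylocta-2,6-dien-1-yl]oxy}methyl)-4-methoxybenzene | COc1ccc(COC/C(I)=C\CC/C(C)=C\CO[Si](C)(C)C(C)(C)C)cc1 | intermediate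
13 | (S)-epichlorohydrin, (2S)-2-(chloromethyl)oxirane | ClC[C@@H]1CO1 | starting material
14 | alkenyllithium from 12 (C–I replaced by C–Li with retained geometry, not isolated) | COc1ccc(COC/C([Li])=C\CC/C(C)=C\CO[Si](C)(C)C(C)(C)C)cc1 | intermediate
15 | (2S,4Z,8Z)-10-[(tert-butyldimethylsilyl)oxy]-1-chloro-4-{[(4-methoxybenzyl)oxy]methyl}-8-methyldeca-4,8-dien-2-ol | ClC[C@@H](O)C/C(COCc1ccc(OC)cc1)=C/CC/C(C)=C\CO[Si](C)(C)C(C)(C)C | intermediate
16 | (2S)-2-[(2Z,6Z)-8-[(tert-butyldimethylsilyl)oxy]-2-{[(4-methoxybenzyl)oxy]methyl}-6-methylocta-2,6-dien-1-yl]oxirane (not isolated) | C(/C(COCc1ccc(OC)cc1)=C/CC/C(C)=C\CO[Si](C)(C)C(C)(C)C)[C@H]1CO1 | intermediate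
17 | (3S,5Z,9Z)-11-[(tert-butyldimethylsilyl)oxy]-5-{[(4-methoxybenzyl)oxy]methyl}-9-methylundeca-1,5,9-trien-3-ol | C=C[C@@H](O)C/C(COCc1ccc(OC)cc1)=C/CC/C(C)=C\CO[Si](C)(C)C(C)(C)C | intermediate
18 | (3S,5Z,9Z)-11-[(tert-butyldimethylsilyl)oxy]-5-(hydroxymethyl)-9-methylundeca-1,5,9-trien-3-ol | C=C[C@@H](O)C/C(CO)=C/CC/C(C)=C\CO[Si](C)(C)C(C)(C)C | intermediate
19 | tigloyl chloride, (2E)-2-methylbut-2-enoyl chloride | C/C=C(\C)C(Cl)=O | starting material
20 | (2Z,6Z)-8-[(tert-butyldimethylsilyl)oxy]-2-[(2S)-2-hydroxybut-3-en-1-yl]-6-methylocta-2,6-dien-1-yl (2E)-2-methylbut-2-enoate | C=C[C@@H](O)C/C(COC(=O)/C(C)=C/C)=C/CC/C(C)=C\CO[Si](C)(C)C(C)(C)C | intermediate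
21 | 2-(bromomethyl)acrylic acid | OC(=O)C(=C)CBr | starting material
22 | (3S,5Z,9Z)-11-[(tert-butyldimethylsilyl)oxy]-9-methyl-5-({[(2E)-2-methylbut-2-enoyl]oxy}methyl)undeca-1,5,9-trien-3-yl 2-(bromomethyl)prop-2-enoate | C=C[C@@H](OC(=O)C(=C)CBr)C/C(COC(=O)/C(C)=C/C)=C/CC/C(C)=C\CO[Si](C)(C)C(C)(C)C | intermediate
23 | (2Z,6Z)-2-{[(2S)-4-(bromomethyl)-5-oxo-2,5-dihydrofuran-2-yl]methyl}-8-[(tert-butyldimethylsilyl)oxy]-6-methylocta-2,6-dien-1-yl (2E)-2-methylbut-2-enoate | BrCC1=C[C@H](C/C(COC(=O)/C(C)=C/C)=C/CC/C(C)=C\CO[Si](C)(C)C(C)(C)C)OC1=O | intermediate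
24 | (2Z,6Z)-2-{[(2S)-4-(bromomethyl)-5-oxo-2,5-dihydrofuran-2-yl]methyl}-8-hydroxy-6-methylocta-2,6-dien-1-yl (2E)-2-methylbut-2-enoate | BrCC1=C[C@H](C/C(COC(=O)/C(C)=C/C)=C/CC/C(C)=C\CO)OC1=O | intermediate
25 | (2Z,6Z)-2-{[(2S)-4-(bromomethyl)-5-oxo-2,5-dihydrofuran-2-yl]methyl}-6-methyl-8-oxoocta-2,6-dien-1-yl (2E)-2-methylbut-2-enoate | BrCC1=C[C@H](C/C(COC(=O)/C(C)=C/C)=C/CC/C(C)=C\C=O)OC1=O | intermediate
26 | allylchromium dichloride from 25 (CH2Br replaced by CH2CrCl2, not isolated) | Cl[Cr](Cl)CC1=C[C@H](C/C(COC(=O)/C(C)=C/C)=C/CC/C(C)=C\C=O)OC1=O | intermediate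
27 | (1(10)Z,4Z,6R,7S,8S)-6-hydroxy-14-[(2E)-2-methylbut-2-enoyloxy]germacra-1(10),4,11(13)-trien-12,8-olide (trans-fused α-methylene-γ-lactone on the cyclodecadiene) | C=C1C(=O)O[C@H]2C/C(COC(=O)/C(C)=C/C)=C/CC/C(C)=C\[C@@H](O)[C@H]12 | intermediate
28 | (1(10)Z,4S,5R,6S,7S,8S)-4,5-epoxy-6-hydroxy-14-[(2E)-2-methylbut-2-enoyloxy]germacra-1(10),11(13)-dien-12,8-olide | C=C1C(=O)O[C@H]2C/C(COC(=O)/C(C)=C/C)=C/CC[C@]3(C)O[C@@H]3[C@@H](O)[C@H]12 | target

**Summary**
Total step count: 18. Longest linear sequence: 18 steps from neryl acetate 1 (13, 19 and 21 are purchased).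

**Three steps most likely to fail**

Step 17 (the proposed new macrocyclisation). The ring may not close, or it may close to the cis-fused or the 6-epi isomer, since the sense of ring fusion rests on a transition-state model. The fallback uses known chemistry, sets out from 20 and comes back at 27. It closes the ring with an acyclic allyl bromide and forms the lactone afterwards under protecting-group control.
- Protect O8 of 20 with 4-methoxybenzyl trichloroacetimidate and La(OTf)3 to give the ether F1.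
- Cross-metathesise its vinyl group with methyl 2-(bromomethyl)acrylate (second-generation Hoveyda–Grubbs catalyst RuCl2(=CH-C6H4-2-OiPr)(H2IMes)) to the acyclic methyl 2-(bromomethyl)enoate F2.
- Remove the TBS group with aqueous HF in MeCN to give the allylic alcohol F3 and oxidise it with MnO2 to the Z-enal F4.
- Close the ten-membered ring by the established chromium-mediated cyclisation of an acyclic 2-(alkoxycarbonyl)allyl bromide onto an aldehyde, run with catalytic CrCl2, Mn powder and Et3SiCl so that O6 emerges as the triethylsilyl ether F5.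
- Cleave the 4-methoxybenzyl ether with DDQ to the C8 alcohol F6 and lactonise onto O8 with catalytic camphorsulfonic acid to the silylated lactone F7.
- Aqueous HF in MeCN then gives 27.

Step 14 (ring-closing metathesis to a trisubstituted butenolide that carries an allylic bromide). The fallback sets out from 20 and comes back at 23.
- Acylate 20 with acryloyl chloride and iPr2NEt to the acrylate F8.
- Ring-closing metathesis, now forming only a disubstituted alkene, gives the unsubstituted butenolide F9.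
- A PBu3-catalysed Morita–Baylis–Hillman hydroxymethylation with aqueous formaldehyde installs C13 as the 3-(hydroxymethyl)butenolide F10.
- Appel bromination (CBr4, PPh3) returns 23.

Step 18 (chemoselectivity against the 1(10)-alkene and facial selectivity of the late epoxidation). The fallback sets out from 24 and comes back at 28. It installs the epoxide before ring closure under reagent control instead of substrate control.
- Sharpless asymmetric epoxidation of the primary Z-allylic alcohol 24 (Ti(OiPr)4, D-(−)-diethyl tartrate, t-BuOOH, 4 Å sieves, −20 °C) gives the epoxy alcohol F11.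
- Dess–Martin oxidation gives the epoxy aldehyde F12.
- Cyclisation of F12 under the step 17 conditions delivers 28 directly. This ring closure must override the Felkin preference of the epoxy aldehyde, which is why it is the fallback and not the main route.

**Further compounds**
F1 | step 17 | (2Z,6Z)-8-[(tert-butyldimethylsilyl)oxy]-2-{(2S)-2-[(4-methoxybenzyl)oxy]but-3-en-1-yl}-6-methylocta-2,6-dien-1-yl (2E)-2-methylbut-2-enoate | C=C[C@@H](OCc1ccc(OC)cc1)C/C(COC(=O)/C(C)=C/C)=C/CC/C(C)=C\CO[Si](C)(C)C(C)(C)C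
F2 | step 17 | methyl (2Z,4S,6Z,10Z)-2-(bromomethyl)-12-[(tert-butyldimethylsilyl)oxy]-4-[(4-methoxybenzyl)oxy]-10-methyl-6-({[(2E)-2-methylbut-2-enoyl]oxy}methyl)dodeca-2,6,10-trienoate | COC(=O)/C(CBr)=C/[C@@H](OCc1ccc(OC)cc1)C/C(COC(=O)/C(C)=C/C)=C/CC/C(C)=C\CO[Si](C)(C)C(C)(C)C
F3 | step 17 | methyl (2Z,4S,6Z,10Z)-2-(bromomethyl)-12-hydroxy-4-[(4-methoxybenzyl)oxy]-10-methyl-6-({[(2E)-2-methylbut-2-enoyl]oxy}methyl)dodeca-2,6,10-trienoate | COC(=O)/C(CBr)=C/[C@@H](OCc1ccc(OC)cc1)C/C(COC(=O)/C(C)=C/C)=C/CC/C(C)=C\CO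
F4 | step 17 | methyl (2Z,4S,6Z,10Z)-2-(bromomethyl)-4-[(4-methoxybenzyl)oxy]-10-methyl-6-({[(2E)-2-methylbut-2-enoyl]oxy}methyl)-12-oxododeca-2,6,10-trienoate | COC(=O)/C(CBr)=C/[C@@H](OCc1ccc(OC)cc1)C/C(COC(=O)/C(C)=C/C)=C/CC/C(C)=C\C=O
F5 | step 17 | methyl (1(10)Z,4Z,6R,7R,8S)-8-[(4-methoxybenzyl)oxy]-14-[(2E)-2-methylbut-2-enoyloxy]-6-[(triethylsilyl)oxy]germacra-1(10),4,11(13)-trien-12-oate | COC(=O)C(=C)[C@@H]1[C@@H](OCc2ccc(OC)cc2)C/C(COC(=O)/C(C)=C/C)=C/CC/C(C)=C\[C@H]1O[Si](CC)(CC)CC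
F6 | step 17 | methyl (1(10)Z,4Z,6R,7R,8S)-8-hydroxy-14-[(2E)-2-methylbut-2-enoyloxy]-6-[(triethylsilyl)oxy]germacra-1(10),4,11(13)-trien-12-oate | COC(=O)C(=C)[C@@H]1[C@@H](O)C/C(COC(=O)/C(C)=C/C)=C/CC/C(C)=C\[C@H]1O[Si](CC)(CC)CC
F7 | step 17 | (1(10)Z,4Z,6R,7R,8S)-14-[(2E)-2-methylbut-2-enoyloxy]-6-[(triethylsilyl)oxy]germacra-1(10),4,11(13)-trien-12,8-olide | C=C1C(=O)O[C@H]2C/C(COC(=O)/C(C)=C/C)=C/CC/C(C)=C\[C@@H](O[Si](CC)(CC)CC)[C@H]12
F8 | step 14 | (3S,5Z,9Z)-11-[(tert-butyldimethylsilyl)oxy]-9-methyl-5-({[(2E)-2-methylbut-2-enoyl]oxy}methyl)undeca-1,5,9-trien-3-yl prop-2-enoate | C=C[C@@H](OC(=O)C=C)C/C(COC(=O)/C(C)=C/C)=C/CC/C(C)=C\CO[Si](C)(C)C(C)(C)C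
F9 | step 14 | (2Z,6Z)-8-[(tert-butyldimethylsilyl)oxy]-6-methyl-2-{[(2S)-5-oxo-2,5-dihydrofuran-2-yl]methyl}octa-2,6-dien-1-yl (2E)-2-methylbut-2-enoate | O=C1C=C[C@H](C/C(COC(=O)/C(C)=C/C)=C/CC/C(C)=C\CO[Si](C)(C)C(C)(C)C)O1
F10 | step 14 | (2Z,6Z)-8-[(tert-butyldimethylsilyl)oxy]-2-{[(2S)-4-(hydroxymethyl)-5-oxo-2,5-dihydrofuran-2-yl]methyl}-6-methylocta-2,6-dien-1-yl (2E)-2-methylbut-2-enoate | OCC1=C[C@H](C/C(COC(=O)/C(C)=C/C)=C/CC/C(C)=C\CO[Si](C)(C)C(C)(C)C)OC1=O
F11 | step 18 | (2Z)-2-{[(2S)-4-(bromomethyl)-5-oxo-2,5-dihydrofuran-2-yl]methyl}-5-[(2S,3R)-3-(hydroxymethyl)-2-methyloxiran-2-yl]pent-2-en-1-yl (2E)-2-methylbut-2-enoate | BrCC1=C[C@H](C/C(COC(=O)/C(C)=C/C)=C/CC[C@]2(C)O[C@@H]2CO)OC1=O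
F12 | step 18 | (2Z)-2-{[(2S)-4-(bromomethyl)-5-oxo-2,5-dihydrofuran-2-yl]methyl}-5-[(2S,3S)-3-formyl-2-methyloxiran-2-yl]pent-2-en-1-yl (2E)-2-methylbut-2-enoate | BrCC1=C[C@H](C/C(COC(=O)/C(C)=C/C)=C/CC[C@]2(C)O[C@@H]2C=O)OC1=O
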